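**Plan** (locants are those of the name of 27 in the compound list: bicycle C1–C8 with O2, oxane 1′–6′, spiro atom C5 = C2′)

- Cuts, in retrosynthetic order: C8 ketone ⇒ carbinol; C4–C8 of the carbocycle (samarium-enolate aldol); C5′–C6′ together with O1′–C6′ of the oxane (silyl enol ether Prins with acetaldehyde); C4–C5 of the δ-lactone (Reformatsky lactonisation); O2–C3 (esterification); C3′–C4′ and C1–C6 (two aldol reactions on pentan-3-one).
- Forward order of rings: δ-lactone (O2, C3, C4, C5, C6, C1) in step 7, oxane spiro-fused to it in step 11, carbocycle (C4, C5, C6, C1, C7, C8) that completes the bicyclo[2.2.2] system in step 16.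
- Enabling feature: in the oxane, O1′ sits between the fully substituted spiro carbon and C6′, a CH(CH3) carbon at the acetaldehyde oxidation level, while C5′ is α to the oxygen-bearing C4′. With C4′ as a ketone, the C5′–C6′ bond joins an enol α-carbon to an oxocarbenium carbon.
- Stereochemistry: C7 from the Roche ester; C1 and C6 by a Felkin-selective boron anti-aldol; C3′ by a 1,3-syn titanium aldol; C5 by a samarium-chelated chair in the Reformatsky step; C5′ and C6′ by the chair Prins transition state; C4′ by equatorial hydride delivery; C4 by the geometry of the bridging aldol.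
- C8 stays at the alcohol/aldehyde level until after the C4′ ketone has been reduced, so no second ketone competes in step 12.

Key step: step 11

Remark: the bromine-bearing carbon of 14–24 is a mixture of epimers (it becomes the quaternary bridgehead only in step 16), and the carbinol configuration drawn for 26 is the one expected from a chelated transition state; either epimer gives 27 in step 17.

**Step 1**
Reactants: 1 methyl (R)-3-hydroxy-2-methylpropanoate
Product: 2 methyl (R)-3-[(tert-butyldiphenylsilyl)oxy]-2-methylpropanoate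
Conditions: TBDPSCl, imidazole, DMF, 0 °C to rt
Reagents that add atoms: tert-butyl(chloro)diphenylsilane, CC(C)(C)[Si](Cl)(c1ccccc1)c1ccccc1
Why: Silylation of the primary alcohol with imidazole catalysis masks the carbon that becomes the C8 aldehyde much later; the stereocentre is not touched.

**Step 2**
Reactants: 2 methyl (R)-3-[(tert-butyldiphenylsilyl)oxy]-2-methylpropanoate
Product: 3 (R)-3-[(tert-butyldiphenylsilyl)oxy]-2-methylpropanal
Conditions: i-Bu2AlH (1.05 equiv), CH2Cl2, −78 °C; Rochelle salt work-up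
Reagents that add atoms: none
Why: Partial ester reduction stops at the aluminium hemiacetal at −78 °C, and the α-chiral aldehyde should be used at once to avoid epimerisation.

**Step 3**
Reactants: 4 pentan-3-one; 3 (R)-3-[(tert-butyldiphenylsilyl)oxy]-2-methylpropanal
Product: 6 (4S,5S,6R)-7-[(tert-butyldiphenylsilyl)oxy]-5-hydroxy-4,6-dimethylheptan-3-one, via boron E-enolate 5 (not isolated)
Conditions: c-Hex2BCl, Et3N, Et2O, 0 °C; then 3, −78 to −20 °C; H2O2, MeOH, pH 7 buffer, 0 °C
Reagents that add atoms: none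
Why: Boron-mediated anti-aldol reaction in which the E-enol borinate reacts through a Zimmerman–Traxler chair (4,5-anti) and adds to the α-methyl aldehyde in the Felkin–Anh sense (5,6-syn), so both new centres follow from the Roche-ester centre.

**Step 4**
Reactants: 6 (4S,5S,6R)-7-[(tert-butyldiphenylsilyl)oxy]-5-hydroxy-4,6-dimethylheptan-3-one; 7 2,2-dibromopropanoic acid
Product: 8 (2R,3S,4S)-1-[(tert-butyldiphenylsilyl)oxy]-2,4-dimethyl-5-oxoheptan-3-yl 2,2-dibromopropanoate
Conditions: DCC, DMAP (cat.), CH2Cl2, 0 °C to rt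
Reagents that add atoms: none
Why: Steglich esterification of the secondary alcohol installs a gem-dibromo propanoate whose α-carbon can later be made nucleophilic twice.

**Step 5**
Reactants: 8 (2R,3S,4S)-1-[(tert-butyldiphenylsilyl)oxy]-2,4-dimethyl-5-oxoheptan-3-yl 2,2-dibromopropanoate; 9 propanal
Product: 11 (3S,4R,6S,7S,8R)-9-[(tert-butyldiphenylsilyl)oxy]-3-hydroxy-4,6,8-trimethyl-5-oxononan-7-yl 2,2-dibromopropanoate, via titanium Z-enolate 10 (not isolated)
Conditions: TiCl4, i-Pr2NEt, CH2Cl2, −78 °C; then 9, −78 °C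
Reagents that add atoms: none
Why: Titanium-mediated syn-aldol reaction in which soft enolisation occurs only at the ethyl CH2 (the ester has no α-hydrogen) and the closed transition state of the Z-enolate adds syn and 1,3-syn to the α′-methyl centre (minimised allylic strain), making the two methyl groups that flank the ketone syn.

**Step 6**
Reactants: 11 (3S,4R,6S,7S,8R)-9-[(tert-butyldiphenylsilyl)oxy]-3-hydroxy-4,6,8-trimethyl-5-oxononan-7-yl 2,2-dibromopropanoate
Product: 12 (3S,4R,6S,7S,8R)-9-[(tert-butyldiphenylsilyl)oxy]-4,6,8-trimethyl-5-oxo-3-[(triethylsilyl)oxy]nonan-7-yl 2,2-dibromopropanoate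
Conditions: TESOTf, 2,6-lutidine, CH2Cl2, −78 °C
Reagents that add atoms: triethylsilyl trifluoromethanesulfonate, CC[Si](CC)(CC)OS(=O)(=O)C(F)(F)F
Why: Silylation removes the only hydroxyl proton that could quench the samarium enolate of step 7.

**Step 7**
Reactants: 12 (3S,4R,6S,7S,8R)-9-[(tert-butyldiphenylsilyl)oxy]-4,6,8-trimethyl-5-oxo-3-[(triethylsilyl)oxy]nonan-7-yl 2,2-dibromopropanoate
Product: 14 (4R,5S,6S)-3-bromo-6-[(2R)-1-[(tert-butyldiphenylsilyl)oxy]propan-2-yl]-4-hydroxy-3,5-dimethyl-4-[(2R,3S)-3-[(triethylsilyl)oxy]pentan-2-yl]oxan-2-one as a mixture of C3 epimers, via samarium bromo enolate 13 (not isolated)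
Conditions: SmI2 (2.1 equiv), THF, −78 °C; aq NH4Cl at −78 °C
Reagents that add atoms: none
Why: Intramolecular samarium diiodide Reformatsky reaction (aldol lactonisation) of a β-acyloxy ketone, in which the bromo enolate from reduction of one C–Br bond adds through a samarium-chelated chair with the ketone oxygen axial and both ring substituents equatorial, setting the tertiary carbinol cis to the C5 methyl and trans to the C6 side chain; two equivalents at −78 °C keep the second bromine.

**Step 8**
Reactants: 14 bromo hydroxy lactone (name as in step 7)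
Product: 15 (4S,5S,6S)-3-bromo-6-[(2R)-1-[(tert-butyldiphenylsilyl)oxy]propan-2-yl]-4-hydroxy-4-[(2R,3S)-3-hydroxypentan-2-yl]-3,5-dimethyloxan-2-one
Conditions: PPTS (cat.), MeOH–CH2Cl2, 0 °C
Reagents that add atoms: none
Why: Acid-catalysed methanolysis cleaves the secondary triethylsilyl ether while the primary tert-butyldiphenylsilyl ether survives.

**Step 9**
Reactants: 15 diol lactone (name as in step 8)
Product: 16 (4R,5S,6S)-3-bromo-6-[(2R)-1-[(tert-butyldiphenylsilyl)oxy]propan-2-yl]-4-hydroxy-3,5-dimethyl-4-[(2S)-3-oxopentan-2-yl]oxan-2-one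
Conditions: Dess–Martin periodinane, NaHCO3, CH2Cl2, 0 °C to rt
Reagents that add atoms: none
Why: Dess–Martin oxidation converts the secondary alcohol into the ethyl ketone under buffered conditions that do not promote retro-aldol cleavage; the tertiary alcohol cannot be oxidised.

**Step 10**
Reactants: 16 hydroxy ketone lactone (name as in step 9)
Product: 17 bis(trimethylsilyl) derivative of 16 (tertiary O-trimethylsilyl ether and Z-trimethylsilyl enol ether toward the ethyl group)
Conditions: TMSOTf (2.5 equiv), Et3N, CH2Cl2, −78 to −40 °C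
Reagents that add atoms: trimethylsilyl trifluoromethanesulfonate, C[Si](C)(C)OS(=O)(=O)C(F)(F)F
Why: Silyl triflate/amine soft enolisation gives the Z-enol ether at the less hindered CH2 rather than at the neopentyl-type methine, and the same reagent silylates the tertiary alcohol, so both groups needed for the Prins step are installed together.

**Step 11**
Reactants: 17 bis(trimethylsilyl) derivative of 16; 18 acetaldehyde
Product: 20 7-bromo-10-[(2R)-1-[(tert-butyldiphenylsilyl)oxy]propan-2-yl]-2,3,5,7,11-pentamethyl-1,9-dioxaspiro[5.5]undecane-4,8-dione, via oxocarbenium triflate 19 (not isolated)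
Conditions: CH3CHO (3 equiv), TMSOTf (0.3 equiv), CH2Cl2, −78 °C; Et3N quench
Reagents that add atoms: none
Why: TMSOTf condenses acetaldehyde with the tertiary trimethylsilyl ether to a silyl hemiacetal and ionises it, with loss of hexamethyldisiloxane, to the E-oxocarbenium ion 19, whose carbon is attacked by the nucleophilic carbon of the tethered Z-silyl enol ether; desilylation of the resulting silyloxocarbenium ion gives the ketone and returns the silyl triflate. The closest known reaction type is the silyl enol ether Prins cyclisation of hydroxy silyl enol ethers with aldehydes to oxan-4-ones, combined with the silyl-triflate-catalysed condensation of silyl ethers with aldehydes that is used to generate oxocarbenium ions for intramolecular capture. The oxane is closed by carbon–carbon bond formation in a 6-(enolendo)-endo-trig mode through a chair transition state. C2 of 20 is set by the E geometry of the oxocarbenium ion, which places its methyl group equatorial in the chair fixed by the equatorial C5 methyl group and by the spiro carbon (methine lactone carbon C11 axial, quaternary bromo carbon C7 equatorial); C3 is set by the Z geometry of the enol ether, which places its methyl group equatorial, and this is also the thermodynamically preferred epimer next to the ketone. The step needs capture of the oxocarbenium ion by the internal enol ether faster than intermolecular addition of the enol ether to acetaldehyde; catalytic silyl triflate at −78 °C activates oxocarbenium ions but not free aldehydes toward enol silanes, and only the ethyl-side enol ether can reach the oxocarbenium carbon in a six-membered array. The tertiary bromide, the lactone and the primary silyl ether are inert, and the stereocentre between the ketone and the spiro carbon is not enolised at −78 °C.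

**Step 12**
Reactants: 20 spiro keto lactone (name as in step 11)
Product: 21 7-bromo-10-[(2R)-1-[(tert-butyldiphenylsilyl)oxy]propan-2-yl]-4-hydroxy-2,3,5,7,11-pentamethyl-1,9-dioxaspiro[5.5]undecan-8-one (axial C4 hydroxyl, cis to the C3 and C5 methyl groups)
Conditions: LiBH(s-Bu)3, THF, −78 °C; aq NH4Cl
Reagents that add atoms: none
Why: Ketone reduction by the bulky borohydride occurs from the equatorial direction because the axial face is blocked by the axial lactone carbon C11 on the spiro centre, giving the axial alcohol; no other ketone is present, and the lactone and tertiary bromide are not reduced at −78 °C.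

**Step 13**
Reactants: 21 axial alcohol (name as in step 12)
Product: 22 7-bromo-10-[(2R)-1-[(tert-butyldiphenylsilyl)oxy]propan-2-yl]-2,3,5,7,11-pentamethyl-8-oxo-1,9-dioxaspiro[5.5]undecan-4-yl acetate
Conditions: Ac2O, DMAP, pyridine, 40 °C
Reagents that add atoms: acetic anhydride, CC(=O)OC(C)=O
Why: DMAP-catalysed acylation esterifies the hindered axial alcohol with retention of configuration.

**Step 14**
Reactants: 22 acetate (name as in step 13)
Product: 23 7-bromo-10-[(2R)-1-hydroxypropan-2-yl]-2,3,5,7,11-pentamethyl-8-oxo-1,9-dioxaspiro[5.5]undecan-4-yl acetate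
Conditions: HF·pyridine, pyridine, THF, 0 °C to rt
Reagents that add atoms: none
Why: Fluoride-mediated desilylation frees the primary alcohol; acetate, lactone and tertiary bromide tolerate buffered HF·pyridine.

**Step 15**
Reactants: 23 primary alcohol (name as in step 14)
Product: 24 7-bromo-2,3,5,7,11-pentamethyl-8-oxo-10-(1-oxopropan-2-yl)-1,9-dioxaspiro[5.5]undecan-4-yl acetate
Conditions: Dess–Martin periodinane, NaHCO3, CH2Cl2, 0 °C
Reagents that add atoms: none
Why: Dess–Martin oxidation gives the α-chiral β-acyloxy aldehyde under non-basic conditions, avoiding epimerisation and β-elimination.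

**Step 16**
Reactants: 24 bromo lactone aldehyde (name as in step 15)
Product: 26 8-hydroxy-4,6,7,3′,5′,6′-hexamethyl-3-oxospiro[2-oxabicyclo[2.2.2]octane-5,2′-oxan]-4′-yl acetate, via samarium lactone enolate 25 (not isolated)
Conditions: SmI2 (2.2 equiv), THF, −78 °C; aq NH4Cl
Reagents that add atoms: none
Why: Intramolecular samarium diiodide Reformatsky-type aldol reaction in which reduction of the tertiary C–Br bond gives the lactone enolate, which adds to the aldehyde tethered at C1 and closes the carbocycle; the quaternary C4 can only form with the configuration imposed by the bridge, and chelation of the aldehyde oxygen to samarium is expected to place the C8 hydroxyl on the lactone side.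

**Step 17**
Reactants: 26 bicyclic carbinol (name as in step 16)
Product: 27 (1R,3′R,4S,4′R,5S,5′R,6S,6′R,7S)-4,6,7,3′,5′,6′-hexamethyl-3,8-dioxospiro[2-oxabicyclo[2.2.2]octane-5,2′-oxan]-4′-yl acetate
Conditions: Dess–Martin periodinane, NaHCO3, CH2Cl2, rt
Reagents that add atoms: none
Why: Dess–Martin oxidation of the C8 carbinol under buffered neutral conditions gives the ketone without exposing the base-sensitive β-acyloxy ketone to enolisation.

**Compound list**

1 | methyl (R)-3-hydroxy-2-methylpropanoate | COC(=O)[C@H](C)CO | starting material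
2 | methyl (R)-3-[(tert-butyldiphenylsilyl)oxy]-2-methylpropanoate | COC(=O)[C@H](C)CO[Si](c1ccccc1)(c1ccccc1)C(C)(C)C | intermediate
3 | (R)-3-[(tert-butyldiphenylsilyl)oxy]-2-methylpropanal | O=C[C@H](C)CO[Si](c1ccccc1)(c1ccccc1)C(C)(C)C | intermediate
4 | pentan-3-one | CCC(=O)CC | starting material
5 | dicyclohexyl[(E)-pent-2-en-3-yloxy]borane (boron E-enolate) | C/C=C(\CC)OB(C1CCCCC1)C1CCCCC1 | intermediate
6 | (4S,5S,6R)-7-[(tert-butyldiphenylsilyl)oxy]-5-hydroxy-4,6-dimethylheptan-3-one | CCC(=O)[C@@H](C)[C@@H](O)[C@H](C)CO[Si](c1ccccc1)(c1ccccc1)C(C)(C)C | intermediate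
7 | 2,2-dibromopropanoic acid | CC(Br)(Br)C(=O)O | starting material
8 | (2R,3S,4S)-1-[(tert-butyldiphenylsilyl)oxy]-2,4-dimethyl-5-oxoheptan-3-yl 2,2-dibromopropanoate | CCC(=O)[C@@H](C)[C@@H](OC(=O)C(C)(Br)Br)[C@H](C)CO[Si](c1ccccc1)(c1ccccc1)C(C)(C)C | intermediate
9 | propanal | CCC=O | starting material
10 | trichlorotitanium Z-enolate of 8 (enolised toward the ethyl group) | C/C=C(\O[Ti](Cl)(Cl)Cl)[C@@H](C)[C@@H](OC(=O)C(C)(Br)Br)[C@H](C)CO[Si](c1ccccc1)(c1ccccc1)C(C)(C)C | intermediate
11 | (3S,4R,6S,7S,8R)-9-[(tert-butyldiphenylsilyl)oxy]-3-hydroxy-4,6,8-trimethyl-5-oxononan-7-yl 2,2-dibromopropanoate | CC[C@H](O)[C@@H](C)C(=O)[C@@H](C)[C@@H](OC(=O)C(C)(Br)Br)[C@H](C)CO[Si](c1ccccc1)(c1ccccc1)C(C)(C)C | intermediate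
12 | (3S,4R,6S,7S,8R)-9-[(tert-butyldiphenylsilyl)oxy]-4,6,8-trimethyl-5-oxo-3-[(triethylsilyl)oxy]nonan-7-yl 2,2-dibromopropanoate | CC[C@H](O[Si](CC)(CC)CC)[C@@H](C)C(=O)[C@@H](C)[C@@H](OC(=O)C(C)(Br)Br)[C@H](C)CO[Si](c1ccccc1)(c1ccccc1)C(C)(C)C | intermediate
13 | diiodosamarium bromo enolate of ester 12 | CC[C@H](O[Si](CC)(CC)CC)[C@@H](C)C(=O)[C@@H](C)[C@@H](OC(O[Sm](I)I)=C(C)Br)[C@H](C)CO[Si](c1ccccc1)(c1ccccc1)C(C)(C)C | intermediate
14 | (4R,5S,6S)-3-bromo-6-[(2R)-1-[(tert-butyldiphenylsilyl)oxy]propan-2-yl]-4-hydroxy-3,5-dimethyl-4-[(2R,3S)-3-[(triethylsilyl)oxy]pentan-2-yl]oxan-2-one (C3 epimers) | CC[C@H](O[Si](CC)(CC)CC)[C@@H](C)[C@]1(O)[C@@H](C)[C@H]([C@H](C)CO[Si](c1ccccc1)(c1ccccc1)C(C)(C)C)OC(=O)C1(C)Br | intermediate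
15 | (4S,5S,6S)-3-bromo-6-[(2R)-1-[(tert-butyldiphenylsilyl)oxy]propan-2-yl]-4-hydroxy-4-[(2R,3S)-3-hydroxypentan-2-yl]-3,5-dimethyloxan-2-one (C3 epimers) | CC[C@H](O)[C@@H](C)[C@]1(O)[C@@H](C)[C@H]([C@H](C)CO[Si](c1ccccc1)(c1ccccc1)C(C)(C)C)OC(=O)C1(C)Br | intermediate
16 | (4R,5S,6S)-3-bromo-6-[(2R)-1-[(tert-butyldiphenylsilyl)oxy]propan-2-yl]-4-hydroxy-3,5-dimethyl-4-[(2S)-3-oxopentan-2-yl]oxan-2-one (C3 epimers) | CCC(=O)[C@@H](C)[C@]1(O)[C@@H](C)[C@H]([C@H](C)CO[Si](c1ccccc1)(c1ccccc1)C(C)(C)C)OC(=O)C1(C)Br | intermediate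
17 | bis(trimethylsilyl) derivative of 16: 4-O-trimethylsilyl ether and Z-trimethylsilyl enol ether of the side-chain ketone toward its ethyl group (other centres as in 16) | C/C=C(\O[Si](C)(C)C)[C@@H](C)[C@]1(O[Si](C)(C)C)[C@@H](C)[C@H]([C@H](C)CO[Si](c1ccccc1)(c1ccccc1)C(C)(C)C)OC(=O)C1(C)Br | intermediate
18 | acetaldehyde | CC=O | starting material
19 | O-ethylidene oxocarbenium triflate derived from 17 (tertiary oxygen bound to CH–CH3 as O+=CH–CH3) | C/C=C(\O[Si](C)(C)C)[C@@H](C)[C@]1([O+]=CC)[C@@H](C)[C@H]([C@H](C)CO[Si](c1ccccc1)(c1ccccc1)C(C)(C)C)OC(=O)C1(C)Br.[O-]S(=O)(=O)C(F)(F)F | intermediate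
20 | 7-bromo-10-[(2R)-1-[(tert-butyldiphenylsilyl)oxy]propan-2-yl]-2,3,5,7,11-pentamethyl-1,9-dioxaspiro[5.5]undecane-4,8-dione (oxane methyl groups all equatorial; C7 epimers) | O=C1[C@H](C)[C@@H](C)O[C@@]2([C@@H]1C)[C@@H](C)[C@H]([C@H](C)CO[Si](c1ccccc1)(c1ccccc1)C(C)(C)C)OC(=O)C2(C)Br | intermediate
21 | 7-bromo-10-[(2R)-1-[(tert-butyldiphenylsilyl)oxy]propan-2-yl]-4-hydroxy-2,3,5,7,11-pentamethyl-1,9-dioxaspiro[5.5]undecan-8-one (axial C4 hydroxyl; C7 epimers) | O[C@@H]1[C@H](C)[C@@H](C)O[C@@]2([C@@H]1C)[C@@H](C)[C@H]([C@H](C)CO[Si](c1ccccc1)(c1ccccc1)C(C)(C)C)OC(=O)C2(C)Br | intermediate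
22 | 7-bromo-10-[(2R)-1-[(tert-butyldiphenylsilyl)oxy]propan-2-yl]-2,3,5,7,11-pentamethyl-8-oxo-1,9-dioxaspiro[5.5]undecan-4-yl acetate (C7 epimers) | CC(=O)O[C@@H]1[C@H](C)[C@@H](C)O[C@@]2([C@@H]1C)[C@@H](C)[C@H]([C@H](C)CO[Si](c1ccccc1)(c1ccccc1)C(C)(C)C)OC(=O)C2(C)Br | intermediate
23 | 7-bromo-10-[(2R)-1-hydroxypropan-2-yl]-2,3,5,7,11-pentamethyl-8-oxo-1,9-dioxaspiro[5.5]undecan-4-yl acetate (C7 epimers) | CC(=O)O[C@@H]1[C@H](C)[C@@H](C)O[C@@]2([C@@H]1C)[C@@H](C)[C@H]([C@H](C)CO)OC(=O)C2(C)Br | intermediate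
24 | 7-bromo-2,3,5,7,11-pentamethyl-8-oxo-10-(1-oxopropan-2-yl)-1,9-dioxaspiro[5.5]undecan-4-yl acetate (C7 epimers; other centres as in 23) | CC(=O)O[C@@H]1[C@H](C)[C@@H](C)O[C@@]2([C@@H]1C)[C@@H](C)[C@H]([C@H](C)C=O)OC(=O)C2(C)Br | intermediate
25 | diiodosamarium lactone enolate of 24 | CC(=O)O[C@@H]1[C@H](C)[C@@H](C)O[C@@]2([C@@H]1C)[C@@H](C)[C@H]([C@H](C)C=O)OC(O[Sm](I)I)=C2C | intermediate
26 | 8-hydroxy-4,6,7,3′,5′,6′-hexamethyl-3-oxospiro[2-oxabicyclo[2.2.2]octane-5,2′-oxan]-4′-yl acetate (all centres shared with 27 as in 27; C8 hydroxyl on the lactone side) | CC(=O)O[C@@H]1[C@H](C)[C@@H](C)O[C@@]2([C@@H]1C)[C@@H](C)[C@H]1OC(=O)[C@]2(C)[C@H](O)[C@H]1C | intermediate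
27 | (1R,3′R,4S,4′R,5S,5′R,6S,6′R,7S)-4,6,7,3′,5′,6′-hexamethyl-3,8-dioxospiro[2-oxabicyclo[2.2.2]octane-5,2′-oxan]-4′-yl acetate (CNP0257416.1) | CC(=O)O[C@@H]1[C@H](C)[C@@H](C)O[C@@]2([C@@H]1C)[C@@H](C)[C@H]1OC(=O)[C@]2(C)C(=O)[C@H]1C | target

**Totals**

Total step count: 17. Longest linear sequence: 17 steps (1 to 27); pentan-3-one, 2,2-dibromopropanoic acid, propanal and acetaldehyde enter directly.

**Steps most likely to fail**

Step 7. The tetrasubstituted bromo enolate may add too slowly to the doubly α-branched ketone, so that protonation of the enolate, or a second reduction followed by β-elimination of the new alkoxide, takes over. The fallback sets out from 12 and returns at 14; it separates carbon–carbon bond formation from bromination. 12 is mono-debrominated with diethyl phosphite and Et3N to the 2-bromopropanoate F1. The less hindered secondary samarium enolate from F1 (SmI2, THF, −78 °C) closes the ring through the same chelated chair to the bromine-free hydroxy lactone F2. The dianion of F2 (LiN(i-Pr)2, 2.2 equiv, THF, −78 °C; alkoxide plus lactone enolate, a Fráter–Seebach-type species that cannot undergo retro-aldol cleavage or β-elimination) is then brominated with CBr4 to give 14.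

Step 11. Condensation at the very hindered tertiary silyl ether may be slow, so that intermolecular Mukaiyama-type addition of the enol silane to acetaldehyde or loss of the enol silane competes; oxonia-Cope scrambling of the spiro centre is a further possibility. The fallback sets out from 16 and returns at 20; it attaches the acetaldehyde carbon to oxygen first, so that the ring closure is unimolecular. 16 is converted with ethyl vinyl ether and PPTS into the 1-ethoxyethyl mixed acetal F3. Enol silylation (TMSOTf, Et3N, −78 °C) gives the Z-trimethylsilyl enol ether F4. Catalytic TMSOTf with 2,6-di-tert-butyl-4-methylpyridine at −78 °C then ionises the acetal with loss of the less hindered ethoxy group, and the same oxocarbenium ion closes to 20.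

Step 16. The samarium enolate may expel the neighbouring oxane oxygen (ring-opening β-elimination) or be protonated before the lactone reaches the boat geometry needed for the bridging aldol, at a stage where material is scarce. The fallback sets out from 16 and returns at 26; it reverses the order of ring construction, so that the carbocycle is closed before the oxane exists and the β-oxygen is a silyl ether.
- 16 is desilylated (HF·pyridine) to the primary alcohol F5 and oxidised (Dess–Martin periodinane) to the keto aldehyde F6.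
- N-(trimethylsilyl)imidazole gives the tertiary trimethylsilyl ether F7, and SmI2 (THF, −78 °C) closes the carbocycle to the bicyclic hydroxy ketone F8.
- TBSOTf and Et3N give the C8 silyl ether and Z-silyl enol ether F9, and acetaldehyde with catalytic TMSOTf gives the spiro oxanone F10 by the same Prins closure.
- LiBH(s-Bu)3 gives the axial alcohol F11, Ac2O with DMAP gives the acetate F12, and HF·pyridine gives 26.

**Further compounds**

F1 | step 7 | (3S,4R,6S,7S,8R)-9-[(tert-butyldiphenylsilyl)oxy]-4,6,8-trimethyl-5-oxo-3-[(triethylsilyl)oxy]nonan-7-yl 2-bromopropanoate (bromide epimers) | CC[C@H](O[Si](CC)(CC)CC)[C@@H](C)C(=O)[C@@H](C)[C@@H](OC(=O)C(C)Br)[C@H](C)CO[Si](c1ccccc1)(c1ccccc1)C(C)(C)C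
F2 | step 7 | 14 with hydrogen in place of bromine: 6-[(2R)-1-[(tert-butyldiphenylsilyl)oxy]propan-2-yl]-4-hydroxy-3,5-dimethyl-4-[(2R,3S)-3-[(triethylsilyl)oxy]pentan-2-yl]oxan-2-one (C3 epimers) | CC[C@H](O[Si](CC)(CC)CC)[C@@H](C)[C@]1(O)[C@@H](C)[C@H]([C@H](C)CO[Si](c1ccccc1)(c1ccccc1)C(C)(C)C)OC(=O)C1C
F3 | step 11 | 1-ethoxyethyl ether of the tertiary alcohol of 16 (acetal epimers) | CCC(=O)[C@@H](C)[C@]1(OC(C)OCC)[C@@H](C)[C@H]([C@H](C)CO[Si](c1ccccc1)(c1ccccc1)C(C)(C)C)OC(=O)C1(C)Br
F4 | step 11 | Z-trimethylsilyl enol ether of F3 (toward the ethyl group) | C/C=C(\O[Si](C)(C)C)[C@@H](C)[C@]1(OC(C)OCC)[C@@H](C)[C@H]([C@H](C)CO[Si](c1ccccc1)(c1ccccc1)C(C)(C)C)OC(=O)C1(C)Br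
F5 | step 16 | 16 without the silyl group (primary alcohol) | CCC(=O)[C@@H](C)[C@]1(O)[C@@H](C)[C@H]([C@H](C)CO)OC(=O)C1(C)Br
F6 | step 16 | keto aldehyde from F5 (1-oxopropan-2-yl side chain) | CCC(=O)[C@@H](C)[C@]1(O)[C@@H](C)[C@H]([C@H](C)C=O)OC(=O)C1(C)Br
F7 | step 16 | tertiary trimethylsilyl ether of F6 | CCC(=O)[C@@H](C)[C@]1(O[Si](C)(C)C)[C@@H](C)[C@H]([C@H](C)C=O)OC(=O)C1(C)Br
F8 | step 16 | 8-hydroxy-4,6,7-trimethyl-5-(3-oxopentan-2-yl)-5-[(trimethylsilyl)oxy]-2-oxabicyclo[2.2.2]octan-3-one | CCC(=O)[C@@H](C)[C@]1(O[Si](C)(C)C)[C@@H](C)[C@H]2OC(=O)[C@]1(C)[C@H](O)[C@H]2C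
F9 | step 16 | 8-O-tert-butyldimethylsilyl ether and Z-tert-butyldimethylsilyl enol ether of F8 | C/C=C(\O[Si](C)(C)C(C)(C)C)[C@@H](C)[C@]1(O[Si](C)(C)C)[C@@H](C)[C@H]2OC(=O)[C@]1(C)[C@H](O[Si](C)(C)C(C)(C)C)[C@H]2C
F10 | step 16 | 8-[(tert-butyldimethylsilyl)oxy]-4,6,7,3′,5′,6′-hexamethylspiro[2-oxabicyclo[2.2.2]octane-5,2′-oxane]-3,4′-dione | O=C1[C@H](C)[C@@H](C)O[C@@]2([C@@H]1C)[C@@H](C)[C@H]1OC(=O)[C@]2(C)[C@H](O[Si](C)(C)C(C)(C)C)[C@H]1C
F11 | step 16 | 8-[(tert-butyldimethylsilyl)oxy]-4′-hydroxy-4,6,7,3′,5′,6′-hexamethylspiro[2-oxabicyclo[2.2.2]octane-5,2′-oxan]-3-one (axial 4′-hydroxyl) | O[C@@H]1[C@H](C)[C@@H](C)O[C@@]2([C@@H]1C)[C@@H](C)[C@H]1OC(=O)[C@]2(C)[C@H](O[Si](C)(C)C(C)(C)C)[C@H]1C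
F12 | step 16 | 8-[(tert-butyldimethylsilyl)oxy]-4,6,7,3′,5′,6′-hexamethyl-3-oxospiro[2-oxabicyclo[2.2.2]octane-5,2′-oxan]-4′-yl acetate | CC(=O)O[C@@H]1[C@H](C)[C@@H](C)O[C@@]2([C@@H]1C)[C@@H](C)[C@H]1OC(=O)[C@]2(C)[C@H](O[Si](C)(C)C(C)(C)C)[C@H]1C
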